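The ratio of target in elm to target in alder at 10.0 min is 2.77, though their partner ratio is 4.00.

| flask | starting material | partner | remark | time |
|---|---|---|---|---|
| larch | 10 mM | 15 mM | run made earlier |  |
| alder | 10 mM | 7.5 mM | run made earlier |  |
| elm | 10 mM | 30 mM | run made earlier |  |
| epsilon | 10 mM (fed, over 8.0 min) | 15.0 mM | all else is in the flask from the start; the feed brings no volume worth counting | 10 min |
| alpha | 10 mM | 15.0 mM (fed, over 8.0 min) | all else is in the flask from the start; the feed brings no volume worth counting | 10 min |
| theta | 10 mM | 15.0 mM | everything together at the start | 10 min |

| run | time / min | target / % | starting material / % |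
|---|---|---|---|
| larch | 1.33 | 7.1 | 2.2 |
| larch | 2.50 | 12.2 | 0 |
| larch | 4.00 | 16.5 | 0 |
| larch | 5.00 | 18.2 | 0 |
| larch | 6.00 | 19.3 | 0.4 |
| alder | 2.00 | 4.6 | 0 |
| alder | 4.00 | 8.4 | 0 |
| alder | 6.00 | 10.9 | 0.5 |
| alder | 8.00 | 12.5 | 0 |
| alder | 10.0 | 13.4 | 0 |
| elm | 0.833 | 7.2 | 9.2 |
| elm | 2.50 | 22.3 | 0.2 |
| elm | 5.00 | 30.5 | 0 |
| elm | 8.00 | 35.4 | 0 |
| elm | 10.0 | 37.1 | 0.5 |

(each reading ± 0.3 percentage points)

- the best flask by amount of target, in percent of the starting material charged; "all alike" if 1.5 percentage points covers them all (epsilon / alpha / theta / all alike)
- amount of target at the end, in percent of the starting material charged, epsilon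
- amount of target at the end, in percent of the starting material charged, alpha
- amount of target at the end, in percent of the starting material charged, theta

So target is not proportional to partner at this time. I read the tables side by side. Larch has 2.00 times the partner of alder. Its target ratio to alder is 1.96 at 4.00 min and 1.77 at 6.00 min. The ratio sinks with time, so I take the pair read at the asked time.

I define the partner exponent as the power of [partner] that target follows at a fixed time and a fixed charge of starting material, an apparent order in partner. From the readings of elm and alder it comes to 0.735.

Theta has 15.0 mM of partner, so scaling alder by the exponent gives 22.3 %. In alpha, [partner] climbs during the feed. Its mean over the run, counted as fed and before any use, is 9.00 mM. Scaling alder to that mean gives 15.3 %. In epsilon, the fed material has a mean age of 6.00 min at the end, so I take the larch reading at that age, 19.3 %, as my estimate for epsilon. So I put theta first.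

The forecast also says theta, with 18 % for epsilon, 11 % for alpha and 22 % for theta. For alpha it reasons that “partner is scarce while the intermediate is richest”. My alpha lies above its high end of 14 %.

The flasks give 19.3 % for epsilon, 18.1 % for alpha and 24.3 % for theta, so theta leads.

    starting material → intermediate (k = 2.90 /min)
    partner + intermediate → target (k = 5.60 /M/min)
    2 intermediate → homo product (k = 0.460 /M/min)
    intermediate → decomposed reagent (k = 0.0260 /min)
    target ⇌ isomer of the product (K = 1.00, k = 0.260 /min)

In theta, starting material went to intermediate with a half-life of 0.24 min, and capture by partner ran on with intermediate at 60.5 % after 5.00 min and 37.8 % at the end, beside 18.7 % of isomer of the product. In alpha, intermediate stood at 75.8 % after 5.00 min with partner at 55.7 % of its charge, and target climbed from 7.54 % to 18.1 % by 10.0 min. Target in alpha over target in theta is 0.745, and the exponent on the mean partner of alpha as fed against the charge of theta gives 0.687. From theta, the exponent puts target in a neighbour flask with 25 mM of partner at 35.4 %, and that flask holds 33.7 % of target.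

The numbers in the tables come from a simulation for substances that don't exist; scatter was added.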